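**The turn.** You have 4 questions on this flask, and the choice among the changes is the one to turn round.

- zeta: solid substrate 0.20 M; coupling partner 0.10 M; run made earlier
- flask: solid substrate 0.20 M; coupling partner 0.200 M; time 4.0 h

zeta run (percent of the solid substrate charged)

| time / min | target / % | starting material / % | solid substrate / % |
|---|---|---|---|
| 2.00 | 0 | 2.0 | 98.3 |
| 6.00 | 0 | 5.2 | 95.0 |
| 12.0 | 0.1 | 8.1 | 90.3 |
| 15.0 | 0 | 10.5 | 88.2 |
| 25.0 | 0.6 | 15.9 | 82.3 |

(scatter of a reading: 0.5 percentage points)

- target at 4.0 h, in percent of the solid substrate charged
- concentration of starting material in solution at 1.0 h, in percent of saturation
- the change that raises the amount of target at 4.0 h, in percent of the solid substrate charged most ("none" if none brings more than 2 percentage points) (south / south-east / west / none)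
- amount of target at 4.0 h, in percent of the solid substrate charged, after south-east

- south: doubling the solubility of the solid substrate, all else as stated
- south-east: doubling the amount of coupling partner, all else as stated
- west: doubling the dissolution coefficient of the solid substrate, all else as stated

- as a solid, counted per litre of solution: solid substrate
- at the start none of the solid substrate is in solution
- starting material is what solid substrate becomes in solution
- starting material means what is dissolved; the solid is not counted in it

**The clock.** Define the clearing time as the time the solid charge takes at the mean rate of loss seen so far: 2.35 h. You read it from the last reading of the zeta run. That run holds the same solid charge as the flask, so you carry the clock over, assuming the coupling partner leaves dissolving alone. The reading at 6.00 min gives 2.00 h, a shorter clock. The loss seems to slow, so treat 2.35 h as a floor.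

**The opposite case.** Your own test for south or west to win: solid keeps dissolving to the end, with the clearing time reaching 4.0 h. In logarithms, the clock stands 0.231 of a decade below that, a factor of 1.70. The margin is thin, and a floor below the time asked shows no clearing before that time. So the readings leave the opposite case open. The target reading of 0.6% lies close to the scatter of 0.5 percentage points, so it gives no clock. You bet on south-east as a judgement, without proof from these readings.

**The result.** The forecast gives 31%, 63%, south-east and 52%, and says “South-east narrowly wins”. The flask gives 25.2%, 43.3%, south-east and 42.3%.

    starting material → intermediate A (k = 1.80 × 10⁻⁴ s⁻¹)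
    coupling partner + intermediate A → intermediate B (k = 7.30 × 10⁻⁴ M⁻¹ s⁻¹)
    coupling partner + intermediate B → target (k = 0.0130 M⁻¹ s⁻¹)
    intermediate B ⇌ intermediate C (K = 0.620, k = 2.70 × 10⁻⁴ s⁻¹)
    intermediate B → side product (k = 1.00 × 10⁻⁴ s⁻¹)
    solid substrate ⇌ starting material, rate k6*(cs6 - [starting material]) while solid is left; crystals form when [starting material] > cs6 (solubility = 0.120 M, k = 2.30 × 10⁻⁴ s⁻¹)

South-east gains 17 points, against 7.6 points for south and 5.3 points for west. At 2.00 h the flask has lost 61.5% of its solid, 0.724 of what the clock allows. The neighbour read at 2.50 h is past the clock, and it still holds 27.1% solid substrate.

The earlier runs and the new flask were generated by integration on assumed constants.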